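All constants belong to no real substance, and the outcome is calculated.

The catalyst here cannot finish a round in less time than its waits add up to, so its rate has a ceiling, whereas the homo dimer route climbs with [substrate] squared.

    catalyst intermediate A → catalyst intermediate B (k1 = 0.019 s⁻¹)
    substrate + catalyst intermediate B ⇌ catalyst intermediate C (K2 = 170 M⁻¹, k2 = 33 M⁻¹ s⁻¹)
    reagent + catalyst intermediate C → spent catalyst (k3 = 0.0014 M⁻¹ s⁻¹)
    catalyst intermediate C → free catalyst + product (k4 = 0.028 s⁻¹)
    2 substrate → homo dimer (k5 = 0.0020 M⁻¹ s⁻¹)
    reagent + free catalyst → catalyst intermediate A (k6 = 0.17 M⁻¹ s⁻¹)

| setting | red | amber | blue | violet |
|---|---|---|---|---|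
| substrate | 10 mM | 10 mM | 10 mM | 10 mM (fed, over 4.00 d) |
| reagent | 2.00 equiv | 2.00 equiv | 2.00 equiv | 2.00 equiv |
| free catalyst | 0.18 mol% | 0.18 mol% | 0.18 mol% | 0.18 mol% |
| time | 4.0 d | 4.0 d |  | 4.0 d |
| remark | a closed flask charged with all of it at once and left for 4.0 d | a tube with plug flow, the mixed feed as stated, residence time 4.0 d | one stirred flow tank at steady state, fed with the mixture as stated, mean residence time 4.0 d | all but substrate at the start; substrate goes in evenly over 4.00 d, the run ends at 4.0 d |

- in percentages every species weighs as the substrate in it: one homo dimer counts as two
- a doubled species enters its step squared and goes two at a time
- the stated concentrations are those of everything mixed, before any reaction; amounts are the same in each set-up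
- the feed brings no volume worth counting
- run time (red): 4.0 d

- the set-up with the highest amount of product at the outlet or at the end, in percent of the substrate put in ("none" if the first two lie within 2 percentage points) (red / amber / blue / violet / none)
- amount of product at the outlet or at the end, in percent of the substrate put in, red
- amount of product at the outlet or at the end, in percent of the substrate put in, amber
- amount of product at the outlet or at the end, in percent of the substrate put in, blue
- amount of product at the outlet or at the end, in percent of the substrate put in, violet

I reckon the waits with reagent as charged and binding of substrate left out. Free catalyst waits 294 s for reagent, catalyst intermediate A waits 52.6 s and catalyst intermediate C waits 35.7 s. The meeting with reagent is longer, so it is the rate-limiting step of the round. The charged catalyst divided by the sum of the waits gives the ceiling 4.07 mM d⁻¹.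

The dimer route uses substrate at twice its constant times [substrate] squared. Setting this equal to the ceiling gives 3.43 mM. This is the even level, the [substrate] at which the catalyst at its ceiling and the dimer route consume substrate equally. There half of the substrate goes each way, which makes it the zero of my scale.

My small table has a row for each case, with the catalyst's rate set against the other rate. The top row is the charge, 10 mM: ceiling 4.07 mM d⁻¹, dimer route 34.6 mM d⁻¹, which is 8.50 times faster. The middle row is the even level, where the two rates are equal. The bottom row is the throughput of blue and violet: ceiling 4.07 mM d⁻¹, substrate supplied at 2.50 mM d⁻¹, which is less.

Red and amber share one time course, since a plug of the tube is a closed flask, and they start in the top row. If I count substrate above the even level as lost to homo dimer and substrate below it as product, their yield is 34.3 %. Blue and violet sit in the bottom row, where the supply is less than a ceiling reckoned for fresh catalyst, charged reagent and no binding, so I expect [substrate] under the even level and far more product. My reckoning stops there.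

The forecast gives 38 % for red, 38 % for amber, 65.7 % for blue and 66.5 % for violet, above my figure for the first two. It names none as best: “Blue and violet come out too close to separate by rough estimate”.

The simulation gives 38.2 % for red, 38.2 % for amber, 65.5 % for blue and 69.7 % for violet, so the best is violet, 4.2 percentage points ahead of blue. In red, homo dimer stood at 61.7 % by 2.00 d, with substrate down to 0.245 %. Violet made product at 1.74 mM d⁻¹ on average, less than the 2.50 mM d⁻¹ supplied, and substrate built up there. Violet's [substrate] read 1.50 mM at 4.00 d and blue's read 1.26 mM, each under the even level. A neighbour of red charged with 0.072 mol% of free catalyst has its even level at 2.17 mM. Scaling red's product by that same root gives 24.2 %, and the neighbour gives 24.7 %.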